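**Strategy.** The route rests on cutting ring A at two bonds: the bond from the angular, methyl-bearing quaternary carbon to the enone CH, and the bond from the ring ketone carbon to the acetyl-bearing olefinic carbon. The excised C(acetyl)=CH unit is methyl vinyl ketone. In one operation an iron-hydride HAT generates the tertiary radical at the angular carbon from an exocyclic methylene on ring B, Giese addition to the enone follows, and the resulting iron enolate closes onto a pendant aldehyde (radical–polar crossover annulation), exploiting the 1,4-relationship of these two ring-A carbons. The precursor is a monocyclic ring-B aldehyde already carrying the tertiary alcohol, the angelate and the acetate.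

Key step: step 9

Remark on the target: the decalin is cis-fused (angular methyl and angular hydroxyl syn); the ring-B C-methyl and acetate lie on the same face as these two groups, and the angelate is anti to the angular hydroxyl.

Assumption: the (R)-prolinol-derived oxazaborolidinium catalyst is taken to give the (1S,2S) cycloadduct 4; if the facial sense proves opposite, its mirror-image catalyst is used.

**Step 1**
Reactants: 1 (E)-3-methylpent-3-en-2-one
Product: 2 (E)-3-methyl-2-[(triisopropylsilyl)oxy]penta-1,3-diene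
Conditions: TIPSOTf, Et3N, CH2Cl2, 0 °C
Reagents that add atoms: triisopropylsilyl trifluoromethanesulfonate, CC(C)[Si](OS(=O)(=O)C(F)(F)F)(C(C)C)C(C)C
Why: Soft enolisation and O-silylation at the methyl ketone gives the cross-conjugated 2-silyloxydiene and leaves the E trisubstituted olefin untouched.

**Step 2**
Reactants: 2 (E)-3-methyl-2-[(triisopropylsilyl)oxy]penta-1,3-diene; 3 methyl vinyl ketone
Product: 4 1-[(1S,2S)-2,3-dimethyl-4-[(triisopropylsilyl)oxy]cyclohex-3-en-1-yl]ethan-1-one
Conditions: chiral oxazaborolidinium triflimide (20 mol %, from (R)-α,α-diphenylprolinol, o-tolylboroxine and Tf2NH), CH2Cl2, −78 to −40 °C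
Reagents that add atoms: none
Why: Catalytic enantioselective Diels–Alder reaction; the 2-silyloxy group ("para") and the terminal methyl ("ortho") both place the acetyl carbon next to the C-methyl carbon, endo approach should set the two new adjacent stereocentres cis, and the catalyst fixes the absolute sense.

**Step 3**
Reactants: 4 1-[(1S,2S)-2,3-dimethyl-4-[(triisopropylsilyl)oxy]cyclohex-3-en-1-yl]ethan-1-one
Product: 5 (3S,4S)-4-acetyl-2,3-dimethylcyclohex-1-en-1-yl trifluoromethanesulfonate
Conditions: CsF, PhNTf2, DME, rt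
Reagents that add atoms: N-phenylbis(trifluoromethanesulfonimide), O=S(=O)(N(c1ccccc1)S(=O)(=O)C(F)(F)F)C(F)(F)F
Why: Fluoride cleaves the silyl enol ether to a regiodefined cesium enolate that is O-triflated in situ (enol silyl ether to enol triflate exchange), so the tetrasubstituted olefin position is kept.

**Step 4**
Reactants: 5 (3S,4S)-4-acetyl-2,3-dimethylcyclohex-1-en-1-yl trifluoromethanesulfonate
Product: 6 (3R,4S)-4-(acetyloxy)-2,3-dimethylcyclohex-1-en-1-yl trifluoromethanesulfonate
Conditions: mCPBA, Na2HPO4, CH2Cl2, rt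
Reagents that add atoms: 3-chloroperoxybenzoic acid, OOC(=O)c1cccc(Cl)c1
Why: Baeyer–Villiger oxidation, in which the secondary ring carbon migrates in preference to methyl with retention of configuration, while the electron-poor enol triflate olefin resists the peracid.

**Step 5**
Reactants: 6 (3R,4S)-4-(acetyloxy)-2,3-dimethylcyclohex-1-en-1-yl trifluoromethanesulfonate; 7 (R)-2,2-dimethyl-1,3-dioxolane-4-carbaldehyde
Product: 8 (1S,2R)-4-[(S)-[(4R)-2,2-dimethyl-1,3-dioxolan-4-yl](hydroxy)methyl]-2,3-dimethylcyclohex-3-en-1-yl acetate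
Conditions: CrCl2 (4 equiv), NiCl2 (2 mol %), DMF, rt
Reagents that add atoms: none
Why: Nozaki–Hiyama–Kishi coupling of the alkenyl triflate tolerates the acetate, and Felkin–Anh (anti) addition to the α-alkoxy aldehyde is expected to set the carbinol centre S, the minor syn epimer being removed by chromatography.

**Step 6**
Reactants: 8 (1S,2R)-4-[(S)-[(4R)-2,2-dimethyl-1,3-dioxolan-4-yl](hydroxy)methyl]-2,3-dimethylcyclohex-3-en-1-yl acetate
Product: 10 (1S,2R,4R)-4-[(R)-[(4R)-2,2-dimethyl-1,3-dioxolan-4-yl](hydroxy)methyl]-4-hydroxy-2-methyl-3-methylidenecyclohexyl acetate, via tertiary allylic hydroperoxide 9 (not isolated)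
Conditions: O2, hν (visible), meso-tetraphenylporphyrin (cat.), CH2Cl2, −20 °C; then PPh3, 0 °C
Reagents that add atoms: dioxygen, O=O
Why: Hydroxyl-directed Schenck ene reaction of singlet oxygen: with the carbinol hydrogen held in the olefin plane by 1,3-allylic strain against the cis ring methyl, oxygen should add to the proximal olefin carbon on the hydroxyl face and take a hydrogen from that cis methyl, giving the threo tertiary hydroperoxide with an exocyclic methylene, which PPh3 reduces.

**Step 7**
Reactants: 10 (1S,2R,4R)-4-[(R)-[(4R)-2,2-dimethyl-1,3-dioxolan-4-yl](hydroxy)methyl]-4-hydroxy-2-methyl-3-methylidenecyclohexyl acetate; 11 angelic acid, (2Z)-2-methylbut-2-enoic acid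
Product: 12 (R)-[(1R,3R,4S)-4-(acetyloxy)-1-hydroxy-3-methyl-2-methylidenecyclohexyl][(4R)-2,2-dimethyl-1,3-dioxolan-4-yl]methyl (2Z)-2-methylbut-2-enoate
Conditions: 2,4,6-trichlorobenzoyl chloride, Et3N, toluene, rt; then 10, 75 °C
Reagents that add atoms: none
Why: Yamaguchi esterification through the mixed anhydride should acylate only the secondary hydroxyl (the tertiary one is inert) and, run without DMAP, is expected to keep the Z geometry of the angelate.

**Step 8**
Reactants: 12 (R)-[(1R,3R,4S)-4-(acetyloxy)-1-hydroxy-3-methyl-2-methylidenecyclohexyl][(4R)-2,2-dimethyl-1,3-dioxolan-4-yl]methyl (2Z)-2-methylbut-2-enoate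
Product: 14 (1S)-1-[(1R,3R,4S)-4-(acetyloxy)-1-hydroxy-3-methyl-2-methylidenecyclohexyl]-2-oxoethyl (2Z)-2-methylbut-2-enoate, via vicinal diol 13 (not isolated)
Conditions: H5IO6, EtOAc, 0 °C to rt
Reagents that add atoms: none
Why: Periodic acid hydrolyses the terminal acetonide and cleaves the liberated 1,2-diol in the same flask (glycol cleavage); no other free vicinal diol is present, so the esters, the tertiary alcohol and the olefins should survive.

**Step 9**
Reactants: 14 (1S)-1-[(1R,3R,4S)-4-(acetyloxy)-1-hydroxy-3-methyl-2-methylidenecyclohexyl]-2-oxoethyl (2Z)-2-methylbut-2-enoate; 3 methyl vinyl ketone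
Product: 15 (1R,4aR,5R,6S,8aR)-6-(acetyloxy)-3-acetyl-2,8a-dihydroxy-4a,5-dimethyldecahydronaphthalen-1-yl (2Z)-2-methylbut-2-enoate (mixture of epimers at C2 and C3)
Conditions: Fe(acac)3 (0.5 equiv), PhSiH3 (2.5 equiv), 3 (3 equiv), (CH2OH)2, EtOH/ClCH2CH2Cl, 0 °C to rt
Reagents that add atoms: none
Why: An iron hydride formed from Fe(acac)3 and PhSiH3 transfers a hydrogen atom to the exocyclic CH2 (Mukaiyama-type MHAT), the tertiary radical at the future angular carbon adds to the CH2 terminus of methyl vinyl ketone (Giese addition), the α-keto radical is reduced by divalent iron to an iron enolate, and this enolate adds to the pendant aldehyde (intramolecular aldol). The closest known reaction type is the HAT-initiated reductive olefin–enone coupling run in its annulative radical–polar crossover form with unsaturated aldehydes. Ring A closes in the aldol event as a 6-(enolexo)-exo-trig cyclisation that follows the intermolecular C–C bond formation, so the operation is a formal [4+2] annulation. The only lasting new stereocentre is the quaternary angular carbon: the enone is expected to add anti to the flanking C-methyl and tertiary hydroxyl, both axial in the chair that keeps the large side chain equatorial, and only this adduct can close without strain to the cis-decalin; the carbinol and acetyl-bearing centres formed in the aldol are erased in steps 10 and 11. The step needs HAT to the 1,1-disubstituted olefin in preference to the trisubstituted, electron-poor angelate, which the steric preference of MHAT for terminal CH2 groups should secure, and excess enone offsets its own reductive aldol with the aldehyde.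

**Step 10**
Reactants: 15 (1R,4aR,5R,6S,8aR)-6-(acetyloxy)-3-acetyl-2,8a-dihydroxy-4a,5-dimethyldecahydronaphthalen-1-yl (2Z)-2-methylbut-2-enoate
Product: 16 (1S,4aR,5R,6S,8aR)-6-(acetyloxy)-3-acetyl-8a-hydroxy-4a,5-dimethyl-2-oxodecahydronaphthalen-1-yl (2Z)-2-methylbut-2-enoate (C3 epimers and enol form)
Conditions: Dess–Martin periodinane, CH2Cl2, 0 °C to rt
Reagents that add atoms: none
Why: Dess–Martin oxidation converts the secondary aldol carbinol to the ketone under near-neutral conditions, the tertiary alcohol cannot react, and all epimers converge on one enolisable β-diketone.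

**Step 11**
Reactants: 16 (1S,4aR,5R,6S,8aR)-6-(acetyloxy)-3-acetyl-8a-hydroxy-4a,5-dimethyl-2-oxodecahydronaphthalen-1-yl (2Z)-2-methylbut-2-enoate
Product: 19 (1S,4aR,5R,6S,8aR)-6-(acetyloxy)-3-acetyl-8a-hydroxy-4a,5-dimethyl-2-oxo-1,2,4a,5,6,7,8,8a-octahydronaphthalen-1-yl (2Z)-2-methylbut-2-enoate (CNP0196241.1), via α-phenylselanyl diketone 17 (not isolated), via selenoxide 18 (not isolated)
Conditions: PhSeCl, pyridine, CH2Cl2, 0 °C; then H2O2 (30% aq), 0 °C to rt
Reagents that add atoms: none
Why: Selenenylation of the β-diketone at its central carbon followed by selenoxide syn-elimination, for which the only β-hydrogens are on the ring CH2, should give the 2-acetyl enone without touching any stereocentre, the quaternary neighbour blocking further enolisation.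

**Compound list**

1 | (E)-3-methylpent-3-en-2-one | CC(=O)/C(C)=C/C | starting material
2 | (E)-3-methyl-2-[(triisopropylsilyl)oxy]penta-1,3-diene | C=C(O[Si](C(C)C)(C(C)C)C(C)C)/C(C)=C/C | intermediate
3 | methyl vinyl ketone (but-3-en-2-one) | C=CC(C)=O | starting material
4 | 1-[(1S,2S)-2,3-dimethyl-4-[(triisopropylsilyl)oxy]cyclohex-3-en-1-yl]ethan-1-one | CC(C)[Si](C(C)C)(C(C)C)OC1=C(C)[C@@H](C)[C@@H](C(C)=O)CC1 | intermediate
5 | (3S,4S)-4-acetyl-2,3-dimethylcyclohex-1-en-1-yl trifluoromethanesulfonate | O=S(=O)(OC1=C(C)[C@@H](C)[C@@H](C(C)=O)CC1)C(F)(F)F | intermediate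
6 | (3R,4S)-4-(acetyloxy)-2,3-dimethylcyclohex-1-en-1-yl trifluoromethanesulfonate | O=S(=O)(OC1=C(C)[C@@H](C)[C@@H](OC(C)=O)CC1)C(F)(F)F | intermediate
7 | (R)-2,2-dimethyl-1,3-dioxolane-4-carbaldehyde | O=C[C@H]1COC(C)(C)O1 | starting material
8 | (1S,2R)-4-[(S)-[(4R)-2,2-dimethyl-1,3-dioxolan-4-yl](hydroxy)methyl]-2,3-dimethylcyclohex-3-en-1-yl acetate | O[C@H]([C@H]2COC(C)(C)O2)C1=C(C)[C@@H](C)[C@@H](OC(C)=O)CC1 | intermediate
9 | (1S,2R,4R)-4-[(R)-[(4R)-2,2-dimethyl-1,3-dioxolan-4-yl](hydroxy)methyl]-4-hydroperoxy-2-methyl-3-methylidenecyclohexyl acetate | O[C@H]([C@H]2COC(C)(C)O2)[C@@]1(OO)CC[C@H](OC(C)=O)[C@H](C)C1=C | intermediate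
10 | (1S,2R,4R)-4-[(R)-[(4R)-2,2-dimethyl-1,3-dioxolan-4-yl](hydroxy)methyl]-4-hydroxy-2-methyl-3-methylidenecyclohexyl acetate | O[C@H]([C@H]2COC(C)(C)O2)[C@@]1(O)CC[C@H](OC(C)=O)[C@H](C)C1=C | intermediate
11 | angelic acid, (2Z)-2-methylbut-2-enoic acid | C/C=C(/C)C(=O)O | starting material
12 | (R)-[(1R,3R,4S)-4-(acetyloxy)-1-hydroxy-3-methyl-2-methylidenecyclohexyl][(4R)-2,2-dimethyl-1,3-dioxolan-4-yl]methyl (2Z)-2-methylbut-2-enoate | C/C=C(/C)C(=O)O[C@H]([C@H]2COC(C)(C)O2)[C@@]1(O)CC[C@H](OC(C)=O)[C@H](C)C1=C | intermediate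
13 | (1R,2R)-1-[(1R,3R,4S)-4-(acetyloxy)-1-hydroxy-3-methyl-2-methylidenecyclohexyl]-2,3-dihydroxypropyl (2Z)-2-methylbut-2-enoate | C/C=C(/C)C(=O)O[C@H]([C@H](O)CO)[C@@]1(O)CC[C@H](OC(C)=O)[C@H](C)C1=C | intermediate
14 | (1S)-1-[(1R,3R,4S)-4-(acetyloxy)-1-hydroxy-3-methyl-2-methylidenecyclohexyl]-2-oxoethyl (2Z)-2-methylbut-2-enoate | C/C=C(/C)C(=O)O[C@H](C=O)[C@@]1(O)CC[C@H](OC(C)=O)[C@H](C)C1=C | intermediate
15 | (1R,4aR,5R,6S,8aR)-6-(acetyloxy)-3-acetyl-2,8a-dihydroxy-4a,5-dimethyldecahydronaphthalen-1-yl (2Z)-2-methylbut-2-enoate, C2/C3 epimer mixture | C/C=C(/C)C(=O)O[C@@H]1C(O)C(C(C)=O)C[C@]2(C)[C@@H](C)[C@@H](OC(C)=O)CC[C@]12O | intermediate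
16 | (1S,4aR,5R,6S,8aR)-6-(acetyloxy)-3-acetyl-8a-hydroxy-4a,5-dimethyl-2-oxodecahydronaphthalen-1-yl (2Z)-2-methylbut-2-enoate | C/C=C(/C)C(=O)O[C@@H]1C(=O)C(C(C)=O)C[C@]2(C)[C@@H](C)[C@@H](OC(C)=O)CC[C@]12O | intermediate
17 | (1S,4aR,5R,6S,8aR)-6-(acetyloxy)-3-acetyl-8a-hydroxy-4a,5-dimethyl-2-oxo-3-(phenylselanyl)decahydronaphthalen-1-yl (2Z)-2-methylbut-2-enoate | C/C=C(/C)C(=O)O[C@@H]1C(=O)C(C(C)=O)([Se]c3ccccc3)C[C@]2(C)[C@@H](C)[C@@H](OC(C)=O)CC[C@]12O | intermediate
18 | selenoxide of 17 (3-(phenylseleninyl) diketone) | C/C=C(/C)C(=O)O[C@@H]1C(=O)C(C(C)=O)([Se](=O)c3ccccc3)C[C@]2(C)[C@@H](C)[C@@H](OC(C)=O)CC[C@]12O | intermediate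
19 | (1S,4aR,5R,6S,8aR)-6-(acetyloxy)-3-acetyl-8a-hydroxy-4a,5-dimethyl-2-oxo-1,2,4a,5,6,7,8,8a-octahydronaphthalen-1-yl (2Z)-2-methylbut-2-enoate | C/C=C(/C)C(=O)O[C@@H]1C(=O)C(C(C)=O)=C[C@]2(C)[C@@H](C)[C@@H](OC(C)=O)CC[C@]12O | target

**Step count and risks**

Total step count: 11. Longest linear sequence: 11 steps (from 1).

Steps most likely to fail:

1. Step 9. The enone may add to the radical on the face syn to the C-methyl and hydroxyl, the iron enolate may be protonated before it closes, or methyl vinyl ketone may undergo its own reductive aldol with the aldehyde. Fallback: the two bonds are made in the opposite order. Starting from 14, a Morita–Baylis–Hillman reaction with 3 (DABCO, THF, 0 °C) would give the α-methylene-β-hydroxy ketone F1. Treating F1 with Fe(acac)3 and PhSiH3 in EtOH would then start an intramolecular MHAT Giese cyclisation (6-endo) in which the tether delivers the acceptor to the side-chain face, and the route is rejoined at 15.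

2. Step 7. Acylation of the hindered secondary alcohol may be slow, and the angelate may isomerise to the E (tiglate) geometry under the forcing conditions. Fallback: the Z olefin is built on the ester instead of carried in. Starting from 10, esterification with 2-[bis(2,2,2-trifluoroethoxy)phosphoryl]propanoic acid (DCC, DMAP, CH2Cl2) would give the phosphonate ester F3. Still–Gennari olefination of F3 with acetaldehyde (KN(SiMe3)2, 18-crown-6, THF, −78 °C) should then give the Z trisubstituted ester, and the route is rejoined at 12.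

3. Step 6. Hydrogen abstraction may occur from ring positions instead of the methyl group, or oxygen may be delivered to the face anti to the hydroxyl (the face away from the pseudoaxial ring methyl). Fallback: oxygen transfer and olefin transposition are separated. Starting from 8, hydroxyl-directed (Henbest, threo-selective) epoxidation with mCPBA and NaHCO3 in CH2Cl2 would give the epoxy alcohol F2. Isomerisation of F2 with diethylaluminium 2,2,6,6-tetramethylpiperidide (Et2Al(NC9H18), toluene, 0 °C), which removes a proton from the methyl group on the epoxide, would open it to the exocyclic allylic tertiary alcohol, and the route is rejoined at 10.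

**Further compounds**

F1 | step 9 | (1R)-1-[(1R,3R,4S)-4-(acetyloxy)-1-hydroxy-3-methyl-2-methylidenecyclohexyl]-2-hydroxy-3-methylidene-4-oxopentyl (2Z)-2-methylbut-2-enoate (carbinol epimers) | C/C=C(/C)C(=O)O[C@H](C(O)C(=C)C(C)=O)[C@@]1(O)CC[C@H](OC(C)=O)[C@H](C)C1=C
F2 | step 6 | threo epoxy alcohol of 8: 3,4-epoxide with the epoxide oxygen cis to the ring C-methyl and acetoxy groups | O[C@H]([C@H]2COC(C)(C)O2)[C@@]13CC[C@H](OC(C)=O)[C@H](C)[C@]1(C)O3
F3 | step 7 | (R)-[(1R,3R,4S)-4-(acetyloxy)-1-hydroxy-3-methyl-2-methylidenecyclohexyl][(4R)-2,2-dimethyl-1,3-dioxolan-4-yl]methyl 2-[bis(2,2,2-trifluoroethoxy)phosphoryl]propanoate | CC(P(=O)(OCC(F)(F)F)OCC(F)(F)F)C(=O)O[C@H]([C@H]2COC(C)(C)O2)[C@@]1(O)CC[C@H](OC(C)=O)[C@H](C)C1=C
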